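**Retrosynthetic overview** (isochromene numbering of the target: C1, O2, C3, C4, C4a, C5 … C8a)
1. Pyran ring (formed last): cut O2–C3 and C3–C4. The precursor is a hydroxy ene-dione made by carbonylative union of an E-vinylstannane side chain, carbon monoxide (which becomes C3) and an allylic chloride at C4.
2. Carbocycle (key step): C4a–C5 bond by copper-catalysed 6-exo atom-transfer radical cyclization of a trichloromethyl ketone onto a vinyl group. The three chlorines end up as the C5 chlorine of the target, the HCl that is eliminated, and the C4 leaving group.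
3. Cyclization precursor: anti allylboration (C8–C8a bond, both stereocentres) of an α-silyloxy aldehyde made from methyl (R)-2-methylglycidate (source of C7), then ester → CCl3 ketone.
4. Side chain: Brown crotylboration of methacrolein, oxolane closure, ozonolysis, chelation-controlled ethynylation (tertiary carbinol), hydrostannation.
5. Ring order: oxolane → carbocycle (radical) → pyran.

Assumption: methyl (2R)-2-methyloxirane-2-carboxylate, buta-2,3-dien-1-ol and ethynylmagnesium bromide solution are bought; metal alkoxides that are only protonated on aqueous work-up are not numbered.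

**Route**

Step 1
Reactants: 1 (E)-but-2-ene; 2 2-methylprop-2-enal (methacrolein)
Product: 6 (3S,4S)-2,4-dimethylhexa-1,5-dien-3-ol, via crotylpotassium 3 (not isolated), via crotylborane 4 (not isolated), via borinate 5 (not isolated)
Conditions: KOtBu, n-BuLi, THF, −78 → −45 °C; (−)-Ipc2BOMe, −78 °C; BF3·OEt2, then 2, −78 °C; NaOH, H2O2, 0 °C → rt
Reagents that add atoms: none
Why: Brown asymmetric crotylboration through a closed chair transition state, in which the E-crotyl geometry gives the anti pair and the isopinocampheyl groups from (+)-α-pinene direct attack to the Si face of the aldehyde, setting both stereocentres (the later oxolane C2 and C3).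

Step 2
Reactants: 6 (3S,4S)-2,4-dimethylhexa-1,5-dien-3-ol
Product: 8 (3S,4S)-3,5-dimethylhex-5-ene-1,4-diol, via alkylborane 7 (not isolated)
Conditions: (c-C6H11)2BH (2.2 equiv), THF, 0 °C → rt; NaOH, H2O2, 0 °C
Reagents that add atoms: hydrogen peroxide, OO
Why: Chemoselective anti-Markovnikov hydroboration–oxidation, in which the bulky dialkylborane adds to the unhindered monosubstituted vinyl group much faster than to the 1,1-disubstituted alkene beside the borinate-capped carbinol, with no stereocentre touched.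

Step 3
Reactants: 8 (3S,4S)-3,5-dimethylhex-5-ene-1,4-diol
Product: 10 (2S,3S)-3-methyl-2-(prop-1-en-2-yl)oxolane, via tosylate 9 (not isolated)
Conditions: TsCl, pyridine, CH2Cl2, 0 → 40 °C
Reagents that add atoms: none
Why: Selective tosylation of the primary hydroxyl followed by 5-exo-tet Williamson etherification by the secondary hydroxyl closes the oxolane at the achiral CH2, so both stereocentres are kept and the ring is trans-2,3-disubstituted.

Step 4
Reactants: 10 (2S,3S)-3-methyl-2-(prop-1-en-2-yl)oxolane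
Product: 12 1-[(2S,3S)-3-methyloxolan-2-yl]ethan-1-one, via ozonide 11 (not isolated)
Conditions: O3, CH2Cl2, −78 °C; then PPh3, −78 °C → rt
Reagents that add atoms: ozone, [O-][O+]=O
Why: Ozonolysis with reductive work-up cleaves the 1,1-disubstituted alkene to the methyl ketone, and the centre next to the carbonyl is already the thermodynamically favoured trans epimer, so it is not scrambled.

Step 5
Reactants: 12 1-[(2S,3S)-3-methyloxolan-2-yl]ethan-1-one; 13 ethynylmagnesium bromide
Product: 14 (2S)-2-[(2S,3S)-3-methyloxolan-2-yl]but-3-yn-2-ol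
Conditions: THF, −78 → −40 °C; then aq. NH4Cl
Reagents that add atoms: none
Why: Chelation-controlled (Cram chelate) Grignard addition, in which magnesium bridges the ring oxygen and the carbonyl oxygen and the acetylide attacks from the side of the C2 hydrogen, setting the tertiary carbinol as S.

Step 6
Reactants: 14 (2S)-2-[(2S,3S)-3-methyloxolan-2-yl]but-3-yn-2-ol
Product: 15 (2S,3E)-2-[(2S,3S)-3-methyloxolan-2-yl]-4-(tributylstannyl)but-3-en-2-ol
Conditions: Bu3SnH, PdCl2(PPh3)2 (2 mol %), THF, 0 °C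
Reagents that add atoms: tributyltin hydride, CCCC[SnH](CCCC)CCCC
Why: Palladium-catalysed syn hydrostannation of the terminal alkyne puts tin on the unhindered terminus, because the quaternary carbinol blocks the internal carbon, and gives the E-vinylstannane.

Step 7
Reactants: 16 methyl (2R)-2-methyloxirane-2-carboxylate
Product: 17 methyl (2R)-2,3-dihydroxy-2-methylpropanoate
Conditions: H2O, HClO4 (cat.), THF, 0 °C → rt
Reagents that add atoms: water, O
Why: Acid-catalysed epoxide hydrolysis in which water opens the glycidic ester at the primary carbon, since the tertiary carbon next to the ester is deactivated, so the quaternary centre keeps its R configuration.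

Step 8
Reactants: 17 methyl (2R)-2,3-dihydroxy-2-methylpropanoate
Product: 18 methyl (2R)-2-methyl-2,3-bis[(triethylsilyl)oxy]propanoate
Conditions: TESOTf, 2,6-lutidine, CH2Cl2, −78 → 0 °C
Reagents that add atoms: triethylsilyl trifluoromethanesulfonate, CC[Si](CC)(CC)OS(=O)(=O)C(F)(F)F
Why: Silyl ether formation with the reactive silyl triflate protects the primary and the tertiary hydroxyl without touching the stereocentre.

Step 9
Reactants: 18 methyl (2R)-2-methyl-2,3-bis[(triethylsilyl)oxy]propanoate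
Product: 20 methyl (2R)-2-methyl-3-oxo-2-[(triethylsilyl)oxy]propanoate, via alkoxysulfonium salt 19 (not isolated)
Conditions: (COCl)2, DMSO, CH2Cl2, −78 → −30 °C; then Et3N, −78 °C → rt
Reagents that add atoms: none
Why: Swern oxidation, under which a primary triethylsilyl ether is cleaved and oxidized directly to the aldehyde while the tertiary silyl ether survives, and the quaternary centre has no hydrogen to epimerize.

Step 10
Reactants: 21 buta-2,3-dien-1-ol
Product: 22 (buta-2,3-dien-1-yloxy)(tert-butyl)dimethylsilane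
Conditions: TBSCl, imidazole, CH2Cl2, 0 °C → rt
Reagents that add atoms: tert-butyldimethylsilyl chloride, CC(C)(C)[Si](C)(C)Cl
Why: Imidazole-promoted silylation protects the primary alcohol so that the later δ-hydroxy ester cannot lactonize.

Step 11
Reactants: 22 (buta-2,3-dien-1-yloxy)(tert-butyl)dimethylsilane; 20 methyl (2R)-2-methyl-3-oxo-2-[(triethylsilyl)oxy]propanoate
Product: 25 methyl (2R,3R,4S)-4-({[tert-butyl(dimethyl)silyl]oxy}methyl)-3-hydroxy-2-methyl-2-[(triethylsilyl)oxy]hex-5-enoate, via allylborane 23 (not isolated), via borinate 24 (not isolated)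
Conditions: (+)-Ipc2BH, Et2O, 0 °C → rt; then 20, −78 °C; then NaBO3·4H2O, THF/H2O, rt
Reagents that add atoms: none
Why: Allene hydroboration gives a γ-substituted allylborane that equilibrates by 1,3-boron shift to the E isomer and then undergoes chair-type allylboration, in which the E geometry gives the anti pair and the isopinocampheyl groups from (−)-α-pinene direct Re-face attack under reagent control, setting C8 (R) and C8a (S) of the target.

Step 12
Reactants: 25 methyl (2R,3R,4S)-4-({[tert-butyl(dimethyl)silyl]oxy}methyl)-3-hydroxy-2-methyl-2-[(triethylsilyl)oxy]hex-5-enoate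
Product: 26 methyl (2R,3R,4S)-4-({[tert-butyl(dimethyl)silyl]oxy}methyl)-2-methyl-2,3-bis[(triethylsilyl)oxy]hex-5-enoate
Conditions: TESOTf, 2,6-lutidine, CH2Cl2, −78 → 0 °C
Reagents that add atoms: triethylsilyl trifluoromethanesulfonate, CC[Si](CC)(CC)OS(=O)(=O)C(F)(F)F
Why: Silyl ether formation caps the secondary hydroxyl so that the β-hydroxy carbonyl unit cannot undergo retro-aldol cleavage in the later basic steps, with no stereocentre affected.

Step 13
Reactants: 26 methyl (2R,3R,4S)-4-({[tert-butyl(dimethyl)silyl]oxy}methyl)-2-methyl-2,3-bis[(triethylsilyl)oxy]hex-5-enoate; 27 dichloromethane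
Product: 30 (3R,4R,5S)-5-({[tert-butyl(dimethyl)silyl]oxy}methyl)-1,1,1-trichloro-3-methyl-3,4-bis[(triethylsilyl)oxy]hept-6-en-2-one, via dichloromethyllithium 28 (not isolated), via lithium enolate 29 (not isolated)
Conditions: 27 (3 equiv), LDA (3.5 equiv), THF, −78 °C → −40 °C; then C2Cl6, −78 → 0 °C
Reagents that add atoms: hexachloroethane, ClC(Cl)(Cl)C(Cl)(Cl)Cl
Why: Acylation of dichloromethyllithium by the non-enolizable ester gives the dichloromethyl ketone, which is deprotonated in the same flask, and electrophilic chlorination of that enolate gives the trichloromethyl ketone without touching any stereocentre.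

Step 14
Reactants: 30 (3R,4R,5S)-5-({[tert-butyl(dimethyl)silyl]oxy}methyl)-1,1,1-trichloro-3-methyl-3,4-bis[(triethylsilyl)oxy]hept-6-en-2-one
Product: 32 (4S,5R,6R)-4-({[tert-butyl(dimethyl)silyl]oxy}methyl)-2-chloro-3-(chloromethyl)-6-methyl-5,6-bis[(triethylsilyl)oxy]cyclohex-2-en-1-one, via trichloride 31 (not isolated)
Conditions: CuCl (20 mol %), tris(2-pyridylmethyl)amine (20 mol %), ClCH2CH2Cl, 80 °C; then DBU (1.1 equiv), 0 °C → rt
Reagents that add atoms: none
Why: Kharasch-type atom-transfer radical cyclization, in which the monovalent copper complex abstracts chlorine to give the electrophilic dichloroacyl radical, this closes 6-exo-trig onto the vinyl group to form the C4a–C5 bond, the primary radical takes chlorine back from the divalent copper chloride complex, and E2 loss of HCl across C4a–C5 then removes the only new stereocentre and leaves the C5 chlorine of the target while C7, C8 and C8a are untouched.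

Step 15
Reactants: 32 (4S,5R,6R)-4-({[tert-butyl(dimethyl)silyl]oxy}methyl)-2-chloro-3-(chloromethyl)-6-methyl-5,6-bis[(triethylsilyl)oxy]cyclohex-2-en-1-one; 15 (2S,3E)-2-[(2S,3S)-3-methyloxolan-2-yl]-4-(tributylstannyl)but-3-en-2-ol; 33 carbon monoxide
Product: 34 (4S,5R,6R)-4-({[tert-butyl(dimethyl)silyl]oxy}methyl)-2-chloro-3-{(3E,5S)-5-hydroxy-5-[(2S,3S)-3-methyloxolan-2-yl]-2-oxohex-3-en-1-yl}-6-methyl-5,6-bis[(triethylsilyl)oxy]cyclohex-2-en-1-one
Conditions: CO (3 atm), Pd2(dba)3 (2.5 mol %), AsPh3 (10 mol %), THF, 50 °C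
Reagents that add atoms: none
Why: Carbonylative Stille coupling, in which zerovalent palladium ionizes the allylic chloride, carbon monoxide inserts at the primary allyl terminus and the acylpalladium couples with the vinylstannane with retention of the E geometry, so that C3 of the target comes from carbon monoxide.

Step 16
Reactants: 34 (4S,5R,6R)-4-({[tert-butyl(dimethyl)silyl]oxy}methyl)-2-chloro-3-{(3E,5S)-5-hydroxy-5-[(2S,3S)-3-methyloxolan-2-yl]-2-oxohex-3-en-1-yl}-6-methyl-5,6-bis[(triethylsilyl)oxy]cyclohex-2-en-1-one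
Product: 36 (7R,8R,8aS)-5-chloro-7,8-dihydroxy-3-{(1E,3S)-3-hydroxy-3-[(2S,3S)-3-methyloxolan-2-yl]but-1-en-1-yl}-7-methyl-1,7,8,8a-tetrahydro-6H-isochromen-6-one (CNP0432723.3), via triol 35 (not isolated)
Conditions: HF·pyridine, pyridine, THF, 0 °C → rt; then PPTS (cat.), rt
Reagents that add atoms: none
Why: Fluoride-mediated desilylation frees the three hydroxyls, and 6-exo-trig hemiketalization of the C1 hydroxyl onto the C3 ketone followed by acid-catalysed dehydration into conjugation closes the pyran ring as the fused dienol ether without affecting any stereocentre.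

**Compound list**
1 | (E)-but-2-ene | C/C=C/C | starting material
2 | 2-methylprop-2-enal (methacrolein) | CC(=C)C=O | starting material
3 | (E)-but-2-enylpotassium (crotylpotassium) | C/C=C/C[K] | intermediate
4 | (E)-but-2-enyl-bis(isopinocampheyl)borane, isopinocampheyl groups from (+)-α-pinene | C/C=C/CB([C@@H]1C[C@@H]2C[C@H]([C@H]1C)C2(C)C)[C@@H]1C[C@@H]2C[C@H]([C@H]1C)C2(C)C | intermediate
5 | (3S,4S)-2,4-dimethylhexa-1,5-dien-3-yl bis(isopinocampheyl)borinate | C=C(C)[C@@H](OB([C@@H]1C[C@@H]2C[C@H]([C@H]1C)C2(C)C)[C@@H]1C[C@@H]2C[C@H]([C@H]1C)C2(C)C)[C@@H](C)C=C | intermediate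
6 | (3S,4S)-2,4-dimethylhexa-1,5-dien-3-ol | C=C(C)[C@@H](O)[C@@H](C)C=C | intermediate
7 | (3S,4S)-6-(dicyclohexylboryl)-2,4-dimethylhex-1-en-3-yl dicyclohexylborinate | C=C(C)[C@@H](OB(C1CCCCC1)C1CCCCC1)[C@@H](C)CCB(C1CCCCC1)C1CCCCC1 | intermediate
8 | (3S,4S)-3,5-dimethylhex-5-ene-1,4-diol | C=C(C)[C@@H](O)[C@@H](C)CCO | intermediate
9 | (3S,4S)-4-hydroxy-3,5-dimethylhex-5-en-1-yl 4-methylbenzenesulfonate | C=C(C)[C@@H](O)[C@@H](C)CCOS(=O)(=O)c1ccc(C)cc1 | intermediate
10 | (2S,3S)-3-methyl-2-(prop-1-en-2-yl)oxolane | C=C(C)[C@H]1OCC[C@@H]1C | intermediate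
11 | 3-methyl-3-[(2S,3S)-3-methyloxolan-2-yl]-1,2,4-trioxolane (ozonide, both epimers at the trioxolane carbon) | CC2(OCOO2)[C@H]1OCC[C@@H]1C | intermediate
12 | 1-[(2S,3S)-3-methyloxolan-2-yl]ethan-1-one | CC(=O)[C@H]1OCC[C@@H]1C | intermediate
13 | ethynylmagnesium bromide | C#C[Mg]Br | starting material
14 | (2S)-2-[(2S,3S)-3-methyloxolan-2-yl]but-3-yn-2-ol | C#C[C@](C)(O)[C@H]1OCC[C@@H]1C | intermediate
15 | (2S,3E)-2-[(2S,3S)-3-methyloxolan-2-yl]-4-(tributylstannyl)but-3-en-2-ol | CCCC[Sn](CCCC)(CCCC)/C=C/[C@](C)(O)[C@H]1OCC[C@@H]1C | intermediate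
16 | methyl (2R)-2-methyloxirane-2-carboxylate | COC(=O)[C@@]1(C)CO1 | starting material
17 | methyl (2R)-2,3-dihydroxy-2-methylpropanoate | COC(=O)[C@](C)(O)CO | intermediate
18 | methyl (2R)-2-methyl-2,3-bis[(triethylsilyl)oxy]propanoate | COC(=O)[C@](C)(O[Si](CC)(CC)CC)CO[Si](CC)(CC)CC | intermediate
19 | {(2R)-3-methoxy-2-methyl-3-oxo-2-[(triethylsilyl)oxy]propoxy}dimethylsulfonium chloride | C[S+](C)OC[C@@](C)(O[Si](CC)(CC)CC)C(=O)OC.[Cl-] | intermediate
20 | methyl (2R)-2-methyl-3-oxo-2-[(triethylsilyl)oxy]propanoate | COC(=O)[C@](C)(O[Si](CC)(CC)CC)C=O | intermediate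
21 | buta-2,3-dien-1-ol | C=C=CCO | starting material
22 | (buta-2,3-dien-1-yloxy)(tert-butyl)dimethylsilane | C=C=CCO[Si](C)(C)C(C)(C)C | intermediate
23 | [(2E)-4-{[tert-butyl(dimethyl)silyl]oxy}but-2-en-1-yl]bis(isopinocampheyl)borane, isopinocampheyl groups from (−)-α-pinene | CC(C)(C)[Si](C)(C)OC/C=C/CB([C@H]1C[C@H]2C[C@@H]([C@@H]1C)C2(C)C)[C@H]1C[C@H]2C[C@@H]([C@@H]1C)C2(C)C | intermediate
24 | bis(isopinocampheyl)borinate of 25 (boron on the C3 oxygen) | COC(=O)[C@](C)(O[Si](CC)(CC)CC)[C@H](OB([C@H]1C[C@H]2C[C@@H]([C@@H]1C)C2(C)C)[C@H]1C[C@H]2C[C@@H]([C@@H]1C)C2(C)C)[C@H](CO[Si](C)(C)C(C)(C)C)C=C | intermediate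
25 | methyl (2R,3R,4S)-4-({[tert-butyl(dimethyl)silyl]oxy}methyl)-3-hydroxy-2-methyl-2-[(triethylsilyl)oxy]hex-5-enoate | COC(=O)[C@](C)(O[Si](CC)(CC)CC)[C@H](O)[C@H](CO[Si](C)(C)C(C)(C)C)C=C | intermediate
26 | methyl (2R,3R,4S)-4-({[tert-butyl(dimethyl)silyl]oxy}methyl)-2-methyl-2,3-bis[(triethylsilyl)oxy]hex-5-enoate | COC(=O)[C@](C)(O[Si](CC)(CC)CC)[C@H](O[Si](CC)(CC)CC)[C@H](CO[Si](C)(C)C(C)(C)C)C=C | intermediate
27 | dichloromethane | ClCCl | starting material
28 | dichloromethyllithium | [Li]C(Cl)Cl | intermediate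
29 | lithium (3R,4R,5S)-5-({[tert-butyl(dimethyl)silyl]oxy}methyl)-1,1-dichloro-3-methyl-3,4-bis[(triethylsilyl)oxy]hepta-1,6-dien-2-olate | [Li]OC(=C(Cl)Cl)[C@](C)(O[Si](CC)(CC)CC)[C@H](O[Si](CC)(CC)CC)[C@H](CO[Si](C)(C)C(C)(C)C)C=C | intermediate
30 | (3R,4R,5S)-5-({[tert-butyl(dimethyl)silyl]oxy}methyl)-1,1,1-trichloro-3-methyl-3,4-bis[(triethylsilyl)oxy]hept-6-en-2-one | ClC(Cl)(Cl)C(=O)[C@](C)(O[Si](CC)(CC)CC)[C@H](O[Si](CC)(CC)CC)[C@H](CO[Si](C)(C)C(C)(C)C)C=C | intermediate
31 | (4S,5R,6R)-4-({[tert-butyl(dimethyl)silyl]oxy}methyl)-2,2-dichloro-3-(chloromethyl)-6-methyl-5,6-bis[(triethylsilyl)oxy]cyclohexan-1-one (both C3 epimers) | O=C1C(Cl)(Cl)C(CCl)[C@@H](CO[Si](C)(C)C(C)(C)C)[C@@H](O[Si](CC)(CC)CC)[C@@]1(C)O[Si](CC)(CC)CC | intermediate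
32 | (4S,5R,6R)-4-({[tert-butyl(dimethyl)silyl]oxy}methyl)-2-chloro-3-(chloromethyl)-6-methyl-5,6-bis[(triethylsilyl)oxy]cyclohex-2-en-1-one | O=C1C(Cl)=C(CCl)[C@@H](CO[Si](C)(C)C(C)(C)C)[C@@H](O[Si](CC)(CC)CC)[C@@]1(C)O[Si](CC)(CC)CC | intermediate
33 | carbon monoxide | [C-]#[O+] | starting material
34 | (4S,5R,6R)-4-({[tert-butyl(dimethyl)silyl]oxy}methyl)-2-chloro-3-{(3E,5S)-5-hydroxy-5-[(2S,3S)-3-methyloxolan-2-yl]-2-oxohex-3-en-1-yl}-6-methyl-5,6-bis[(triethylsilyl)oxy]cyclohex-2-en-1-one | O=C1C(Cl)=C(CC(=O)/C=C/[C@](C)(O)[C@H]2OCC[C@@H]2C)[C@@H](CO[Si](C)(C)C(C)(C)C)[C@@H](O[Si](CC)(CC)CC)[C@@]1(C)O[Si](CC)(CC)CC | intermediate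
35 | (4S,5R,6R)-2-chloro-5,6-dihydroxy-3-{(3E,5S)-5-hydroxy-5-[(2S,3S)-3-methyloxolan-2-yl]-2-oxohex-3-en-1-yl}-4-(hydroxymethyl)-6-methylcyclohex-2-en-1-one | O=C1C(Cl)=C(CC(=O)/C=C/[C@](C)(O)[C@H]2OCC[C@@H]2C)[C@@H](CO)[C@@H](O)[C@@]1(C)O | intermediate
36 | (7R,8R,8aS)-5-chloro-7,8-dihydroxy-3-{(1E,3S)-3-hydroxy-3-[(2S,3S)-3-methyloxolan-2-yl]but-1-en-1-yl}-7-methyl-1,7,8,8a-tetrahydro-6H-isochromen-6-one | C[C@H]1CCO[C@@H]1[C@@](C)(O)/C=C/C1=CC2=C(Cl)C(=O)[C@](C)(O)[C@H](O)[C@@H]2CO1 | target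

**Step count and risks**
Total step count: 16. Longest linear sequence: 9 steps (steps 7, 8, 9, 11, 12, 13, 14, 15, 16, from 16 to 36).

Most likely to fail, step 14 (radical ring closure and elimination). The dichloroacyl radical could close 7-endo or abstract the allylic hydrogen at C8a, and 32 is a reactive allylic chloride that DBU or the neighbouring silyl ether could attack. The fallback replaces the radical closure by an organochromium one; it sets out from 30 and comes back at 32. Wacker oxidation (PdCl2, CuCl, O2, DMF/H2O) of the vinyl group of 30 gives the methyl ketone (3R,4R,5S)-5-({[tert-butyl(dimethyl)silyl]oxy}methyl)-1,1,1-trichloro-3-methyl-3,4-bis[(triethylsilyl)oxy]heptane-2,6-dione F1. Excess CrCl2 in THF turns the trichloromethyl ketone into a chromium enolate that adds to the new ketone and, after a further reduction, loses the chromium alkoxide to give the 2-chloro-3-methylcyclohexenone F2. Kinetic deprotonation of the ring methyl group (LiHMDS, Et3SiCl, −78 °C) gives the cross-conjugated triethylsilyl dienol ether F3, and N-chlorosuccinimide chlorinates its exocyclic terminus to return 32.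

Second, step 13 (ester to trichloromethyl ketone in one flask). The ester sits on a fully substituted carbon and may react too slowly with the short-lived carbenoid, or the tetrahedral adduct may not collapse before the chlorinating agent is added. The fallback uses aldehyde addition and oxidation in place of ester acylation; it sets out from 26 and comes back at 30. DIBAL-H reduces 26 to the primary alcohol (2S,3R,4S)-4-({[tert-butyl(dimethyl)silyl]oxy}methyl)-2-methyl-2,3-bis[(triethylsilyl)oxy]hex-5-en-1-ol F4. Dess–Martin periodinane gives the aldehyde F5. Chloroform and LiHMDS at −78 °C add the trichloromethyl anion to give the trichloromethyl carbinol F6, and a second Dess–Martin oxidation returns 30.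

Third, step 15 (carbonylative Stille union). Direct coupling without carbon monoxide uptake, or diversion of the allylpalladium species as a palladium dienolate, would give the wrong skeleton. The fallback uses an acylzirconium nucleophile in place of the palladium carbonylation; it sets out from 14 (the side chain before stannylation, which again meets 32) and comes back at 36. TESOTf and 2,6-lutidine give the silyl ether F7. Cp2Zr(H)Cl adds across the alkyne to give the E-alkenylzirconocene chloride F8. Carbon monoxide (1 atm) inserts to give the acylzirconocene chloride F9. Coupling with the allylic chloride 32 under catalysis by copper iodide (CuI) gives the fully silylated ene-dione F10, which the conditions of step 16 convert into 36.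

Further compounds
F1 | step 14 | (3R,4R,5S)-5-({[tert-butyl(dimethyl)silyl]oxy}methyl)-1,1,1-trichloro-3-methyl-3,4-bis[(triethylsilyl)oxy]heptane-2,6-dione | ClC(Cl)(Cl)C(=O)[C@](C)(O[Si](CC)(CC)CC)[C@H](O[Si](CC)(CC)CC)[C@H](CO[Si](C)(C)C(C)(C)C)C(C)=O
F2 | step 14 | (4S,5R,6R)-4-({[tert-butyl(dimethyl)silyl]oxy}methyl)-2-chloro-3,6-dimethyl-5,6-bis[(triethylsilyl)oxy]cyclohex-2-en-1-one | O=C1C(Cl)=C(C)[C@@H](CO[Si](C)(C)C(C)(C)C)[C@@H](O[Si](CC)(CC)CC)[C@@]1(C)O[Si](CC)(CC)CC
F3 | step 14 | triethylsilyl dienol ether of F2 (2-chloro-3-methylidene-1-[(triethylsilyl)oxy]cyclohex-1-ene core, stereocentres as in F2) | CC[Si](CC)(CC)OC1=C(Cl)C(=C)[C@@H](CO[Si](C)(C)C(C)(C)C)[C@@H](O[Si](CC)(CC)CC)[C@@]1(C)O[Si](CC)(CC)CC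
F4 | step 13 | (2S,3R,4S)-4-({[tert-butyl(dimethyl)silyl]oxy}methyl)-2-methyl-2,3-bis[(triethylsilyl)oxy]hex-5-en-1-ol | OC[C@](C)(O[Si](CC)(CC)CC)[C@H](O[Si](CC)(CC)CC)[C@H](CO[Si](C)(C)C(C)(C)C)C=C
F5 | step 13 | (2R,3R,4S)-4-({[tert-butyl(dimethyl)silyl]oxy}methyl)-2-methyl-2,3-bis[(triethylsilyl)oxy]hex-5-enal | O=C[C@](C)(O[Si](CC)(CC)CC)[C@H](O[Si](CC)(CC)CC)[C@H](CO[Si](C)(C)C(C)(C)C)C=C
F6 | step 13 | 5-({[tert-butyl(dimethyl)silyl]oxy}methyl)-1,1,1-trichloro-3-methyl-3,4-bis[(triethylsilyl)oxy]hept-6-en-2-ol (both carbinol epimers, other stereocentres as in 30) | ClC(Cl)(Cl)C(O)[C@](C)(O[Si](CC)(CC)CC)[C@H](O[Si](CC)(CC)CC)[C@H](CO[Si](C)(C)C(C)(C)C)C=C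
F7 | step 15 | triethyl({(2S)-2-[(2S,3S)-3-methyloxolan-2-yl]but-3-yn-2-yl}oxy)silane | C#C[C@](C)(O[Si](CC)(CC)CC)[C@H]1OCC[C@@H]1C
F8 | step 15 | chlorobis(cyclopentadienyl){(1E,3S)-3-[(2S,3S)-3-methyloxolan-2-yl]-3-[(triethylsilyl)oxy]but-1-en-1-yl}zirconium | Cl[Zr](/C=C/[C@](C)(O[Si](CC)(CC)CC)[C@H]1OCC[C@@H]1C)(C1C=CC=C1)C1C=CC=C1
F9 | step 15 | chlorobis(cyclopentadienyl){(2E,4S)-4-[(2S,3S)-3-methyloxolan-2-yl]-4-[(triethylsilyl)oxy]pent-2-enoyl}zirconium | Cl[Zr](C(=O)/C=C/[C@](C)(O[Si](CC)(CC)CC)[C@H]1OCC[C@@H]1C)(C1C=CC=C1)C1C=CC=C1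
F10 | step 15 | triethylsilyl ether of 34 at the side-chain tertiary hydroxyl | O=C1C(Cl)=C(CC(=O)/C=C/[C@](C)(O[Si](CC)(CC)CC)[C@H]2OCC[C@@H]2C)[C@@H](CO[Si](C)(C)C(C)(C)C)[C@@H](O[Si](CC)(CC)CC)[C@@]1(C)O[Si](CC)(CC)CC
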